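The earlier runs and the new flask were generated by integration with constants of no real substance.

The solid substrate left and what has gone from it add up to the charge at every reading, so in the amber run the fall of the solid is itself a rate, and I read that rate first.

| flask | solid substrate | remark | time |
|---|---|---|---|
| amber | 0.32 M | run made earlier |  |
| Sunday's | 1.2 M |  | 8.0 h |
| Monday's | 0.80 M |  | 8.0 h |
| Thursday's | 2.5 M |  | 8.0 h |
| Saturday's | 1.5 M |  | 8.0 h |
| Wednesday's | 3.0 M |  | 8.0 h |
| Tuesday's | 0.40 M |  | 8.0 h |

- amber (time / h: ring / %, solid substrate / %): 0.667: 3.2, 83.1; 1.33: 6.0, 64.7; 2.50: 17.5, 38.1; 4.00: 35.9, 4.8; 8.00: 58.9, 0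

(standard deviation of a reading: 1 percentage point)

- as a solid, counted per litre of solution: solid substrate
- what was read earlier has a scatter of 1 percentage point, one standard deviation
- at the start none of the solid substrate is in solution
- what has only dissolved of solid substrate counts as not reacted

- all flasks from highest to lowest amount of ring, in percent of the solid substrate charged, at 8.0 h (Sunday's / Monday's / Thursday's / Saturday's / Wednesday's / Tuesday's)
- the amount of ring, in percent of the solid substrate charged of the flask you put first, at 8.0 h
- the amount of ring, in percent of the solid substrate charged of the flask you put last, at 8.0 h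

Up to its first reading the amber run lost solid at 0.0811 M h⁻¹, and between 2.50 h and 4.00 h at 0.0710 M h⁻¹. That is a slowing by a factor of 0.875, which a scatter of 1 percentage point per reading can only just show. Accumulated up to 4.00 h, the solid fell at 0.0762 M h⁻¹ on average, a zero-order feed in the usual term, and I assumed from this one run that it does not depend on the charge.

I call the charge this feed takes out of the solid within the asked time the reach: 0.609 M. Five charges stand above it, so I expected those flasks to feed alike and make equal ring per litre, their percentages falling as the charge rises. Amber's ring grew at 0.0393 M h⁻¹ between 2.50 h and 4.00 h. Held to 8.0 h, that gives 0.272 M, which is 34.0% of Monday's charge and 9.06% of Wednesday's. Tuesday's charge lies under the reach and should run out near 5.25 h, so I put Tuesday's first, somewhat below amber's final 58.9%.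

The forecast gave Tuesday's > Monday's > Sunday's > Saturday's > Thursday's > Wednesday's, with 56% and 9.7%, holding that “each makes the same absolute ring”.

The flasks gave Tuesday's > Monday's > Sunday's > Saturday's > Thursday's > Wednesday's, with 55.4% for the first and 9.09% for the last.

    starting material ⇌ ring (K = 34.0, k = 0.360 h⁻¹)
    2 starting material → open dimer (k = 1.20 L mol⁻¹ h⁻¹)
    starting material + open dimer → open trimer (k = 0.240 L mol⁻¹ h⁻¹)
    solid substrate ⇌ starting material, rate k4*(cs4 - [starting material]) while solid is left; crystals form when [starting material] > cs4 (solubility = 0.670 M, k = 0.130 h⁻¹)

The reach leaves 79.7% of Wednesday's charge as solid at the asked time, and Wednesday's flask holds 80.2%. Tuesday's ring stands at 55.4% mainly because two starting material turn into open dimer: with that step taken away, the same flask gives 81.1%. Scaled to 3.0 h, the reach leaves 42.9% of Tuesday's charge as solid, and Tuesday's flask read at that time holds 41.9%.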